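It was impossible to part partner from precatalyst in the two earlier runs: Saturday's raised both at once, at the same starting material and temperature.

| setting | Thursday's | Saturday's | autumn | winter |
|---|---|---|---|---|
| starting material | 11 mM | 11 mM | 4.0 mM | 11 mM |
| partner | 8.1 mM | 12.1 mM | 12.1 mM | 12.1 mM |
| precatalyst | 11 µM | 22 µM | 11 µM | 11 µM |
| temperature | 50 °C | 50 °C | 30 °C | 50 °C |
| remark | run made earlier | run made earlier |  |  |
| time |  |  | 1.0 h | 1.0 h |

| run | time / min | product / % | starting material / % |
|---|---|---|---|
| Thursday's | 0.667 | 0 | 102 |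
| Thursday's | 2.00 | 2 | 98 |
| Thursday's | 3.00 | 0 | 99 |
| Thursday's | 5.00 | 4 | 101 |
| Thursday's | 8.00 | 4 | 94 |
| Thursday's | 10.0 | 4 | 92 |
| Thursday's | 12.0 | 7 | 91 |
| Saturday's | 1.00 | 2 | 97 |
| Saturday's | 1.33 | 0 | 97 |
| Saturday's | 2.00 | 2 | 95 |
| Saturday's | 3.00 | 2 | 98 |
| Saturday's | 5.00 | 7 | 96 |
| Saturday's | 8.00 | 11 | 91 |
| Saturday's | 12.0 | 21 | 79 |

(standard deviation of a reading: 2 percentage points)

- what was read earlier has a scatter of 2 percentage points, one standard deviation
- the earlier runs do not show what temperature does; that part of a forecast is a guess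

- the winner by amount of product, in percent of the starting material charged; "neither" if no more than 2 percentage points parts them (autumn / winter / neither)
- how much product is there at the end, in percent of the starting material charged: autumn
- how much product is there at the end, in percent of the starting material charged: winter

Their joint effect could still be tested, so I defined the turnover yield, a turnover number per unit of partner: product formed per precatalyst charged, divided by the partner charged, at 12.0 min and 50 °C. Thursday's reading of 7% gave 8.64 mM⁻¹, and Saturday's 21% gave 8.68 mM⁻¹, the same within the scatter of 2 percentage points on a small reading. Held at that time and temperature, my turnover yield put winter at 10.5% after 12.0 min. It gave me nothing for the full hour, or for autumn's 30 °C.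

The forecast used the same two readings, saying their rise “fits first order in both catalyst” and partner. It named winter as the winner, with winter at 55% (32% to 88%) and autumn at 12% (4% to 35%).

The flask gave winter 64.8% and autumn 17.9%, so winter won, and both values lay above the forecast's but inside its ranges.

    starting material + free catalyst ⇌ catalyst intermediate A (K = 220 L mol⁻¹, k = 14300 L mol⁻¹ s⁻¹, Ea = 19.0 kJ mol⁻¹, ΔH = 9.00 kJ mol⁻¹)
    partner + catalyst intermediate A ⇌ catalyst intermediate B (K = 42.0 L mol⁻¹, k = 25700 L mol⁻¹ min⁻¹, Ea = 41.0 kJ mol⁻¹, ΔH = −31.0 kJ mol⁻¹)
    catalyst intermediate B → free catalyst + product (k = 104 min⁻¹, Ea = 69.0 kJ mol⁻¹)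
    precatalyst → free catalyst (k = 0.103 min⁻¹, Ea = 90.0 kJ mol⁻¹)
    partner ⇌ dormant form (K = 0.180, k = 0.452 min⁻¹, Ea = 84.0 kJ mol⁻¹, ΔH = −25.0 kJ mol⁻¹)
    (constants at 50 °C)

Temperature is the main reason autumn trailed winter: autumn's flask run at 50 °C gave 92.6%, against its 17.9%. Winter itself stood at 10.4% after 12.0 min, against my 10.5%, and I used the turnover yield again at one temperature and one time. Autumn's own value at 30 °C and 1.0 h is 5.37 mM⁻¹. Held for autumn's neighbour, charged with 0.0027 mM of precatalyst at the same temperature and time, it gives 4.39%, and that neighbour gave 4.63%.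

The readings were computed on assumed constants, and the scatter is random.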